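## Analysis of the target

The target, numbered 9 below, is the hexacosyl ester of 3-(4-hydroxyphenyl)propanoic acid. It has a para-disubstituted benzene ring carrying a free phenol on one side and, on the other, a two-carbon tether to an ester carbonyl whose alkoxy oxygen bears an unbranched, saturated chain of 26 carbons. There is one ring, no stereocentre and no double bond outside the arene, so no configuration has to be controlled. The groups that need care are the phenol O–H, which is acidic, nucleophilic and a ligand for metals, and the single ester, which must not be exchanged or cleaved once in place. The difficulty is practical and regiochemical: the chain must be joined to oxygen strictly through its terminal carbon, C26 components are waxy and hard to separate from long-chain by-products, and the phenol must be told apart from the carboxyl group. The plan rests on the O–C1 bond of the hexacosyl group together with the adjacent C1–C2 bond. If C1 and C2 are read as the former sp carbons of a terminal alkyne, the ester oxygen to C1 bond can be made by adding the carboxylic acid O–H across that alkyne with oxygen at the terminal carbon. The unsaturation left at C1=C2 is then removed by hydrogenation, which also unmasks the phenol if it is carried as a benzyl ether.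

## Retrosynthetic reasoning

**Target 9 back to enol ester 7, through 8.** No skeletal bond is cut in the first backward move. Two hydrogen-labile elements are added instead: a C1=C2 double bond in the chain, which turns the alkyl ester into an enol ester, and a benzyl group on the phenol oxygen. Both are chosen because one heterogeneous hydrogenation removes them, the alkene first (giving 8) and the benzyl ether second, so the protecting group costs no step of its own. The forward reaction has to saturate the alkene and cleave the O-benzyl bond without breaking the C–O bond between the ester oxygen and the chain.

**Enol ester 7 back to acid 3 and alkyne 6.** The bond cut is the one between the ester oxygen and chain C1. Cutting here divides the molecule at its natural seam into the aryl propanoic acid and the whole C26 chain. It is also the only disconnection of 7 that needs neither an activated acyl derivative nor a C26 alcohol, because the O–H of 3 is simply added across the triple bond of 6. The forward reaction has to deliver oxygen to the terminal carbon and hydrogen to C2. A proton-catalysed or π-acid-catalysed addition would give the opposite regiochemistry, whereas ruthenium catalysis through a vinylidene gives the required one. The phenol is carried as its benzyl ether in 3 so that the carboxylic acid is the only O–H donor offered to the catalyst.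

**Alkyne 6 back to bromide 4 and acetylide complex 5.** The C2–C3 bond of the chain, the sp–sp3 bond next to the triple bond, is cut. This is the one place in an otherwise featureless chain where the polarity is unambiguous: an acetylide anion against a primary alkyl bromide. It takes the chain back to a C24 electrophile and a two-carbon nucleophile. The forward reaction is a substitution that must outrun elimination and needs a medium in which a C24 bromide dissolves.

**Acid 3 back to acid 1 and benzyl bromide 2.** The benzylic C–O bond of the ether is cut, which leaves 1, a compound that already holds every carbon of the aryl half. The forward reaction has to alkylate the phenoxide and leave the carboxyl group free. The large difference in nucleophilicity between the two anions of the dianion allows this in one operation.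

## Alternatives that were turned down

**Alternative 1:** The disconnection lies in the aromatic ring itself. Phenol 9 is taken back to the cyclohexenone hexacosyl 3-(4-oxocyclohex-2-en-1-yl)propanoate A3 (racemic), and A3 is opened across ring bonds C4–C5 and C2=C3 to the aldehyde ester hexacosyl 5-oxopentanoate A1 and methyl vinyl ketone A2. In the forward key step a secondary amine with a carboxylic acid co-catalyst converts A1 into its enamine, which adds to A2 in a Michael reaction. Intramolecular aldol condensation then closes the six-membered ring, and a separate dehydrogenation would aromatise A3 to 9.

- For it: the ring formation is metal-free and well understood. The phenol appears only in the last step and never needs a protecting group, and on that point this plan is stronger than the chosen one.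
- Against it: the para-substituted benzene ring is already complete in compound 1, so the annulation solves a problem the structure does not pose. The ring stereocentre of A3 is made only to be destroyed. A change of oxidation level has to be carried out at the end on a waxy substrate. A2 polymerises and the aldehyde of A1 can self-condense under the same catalysis. A1 must first be assembled from 1-hexacosanol A4, so the ester O–C1 bond is still made by classical esterification of the very alcohol the chosen route avoids.
- Comparison: at least four operations in line are needed (two to A1, the annulation, the aromatisation) against three for the chosen route. In place of freedom from protecting groups, the chosen strategy offers an aromatic ring that is never built or put at risk, and a benzyl ether whose removal costs no extra step.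

**Alternative 2:** The cut is made in the middle of the chain, at the C11–C12 bond counted from the ester oxygen. The forward key step is a mixed Kolbe electrolysis. 12-[3-(4-Acetoxyphenyl)propanoyloxy]dodecanoic acid A5 and an excess of palmitic acid A6 are oxidised together at a platinum anode. Each carboxylate loses its carboxyl carbon, and the undecyl and pentadecyl radicals combine to give hexacosyl 3-(4-acetoxyphenyl)propanoate A7, which selective deacetylation would convert into 9.

- For it: the chain comes from C12 and C16 fatty acid feedstocks, which are far cheaper and easier to obtain than any C24 or C26 reagent. On feedstock cost this plan is stronger than the chosen one, and it needs no transition-metal catalyst.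
- Against it: radical–radical coupling is statistical, so both symmetrical dimers form beside A7. They are long-chain waxes of very similar behaviour, which is the worst separation problem this target can pose. The excess of A6 needed to favour the cross product makes the hydrocarbon dimer the main product by mass. The electron-rich aryl ring and the aryl acetate are exposed to a high anode potential and to a partly neutralised alcoholic electrolyte, which invites ring oxidation and acyl exchange. A5 itself takes several steps and has its own phenol/acid differentiation problem.
- Comparison: the chosen route builds the chain by a polar, one-to-one C–C coupling of defined partners and so gives a single chain length, which matters more here than cheap feedstock.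

**Alternative 3:** Here the ester carbonyl carbon is excised. Both its bond to C-alpha and its bond to the alkoxy oxygen are cut, giving 1-(benzyloxy)-4-vinylbenzene A8, carbon monoxide A9 and 1-hexacosanol A4. The forward key step is a palladium-catalysed, linear-selective hydroalkoxycarbonylation. A palladium hydride, generated from a divalent palladium precatalyst with a bulky chelating bis(di-tert-butylphosphino) ligand and a sulfonic acid, adds to the styrene. A9 then inserts, and alcoholysis of the acyl palladium species by A4 releases hexacosyl 3-(4-benzyloxyphenyl)propanoate A10.

- For it: two bonds form in one three-component step. A10 is the same compound as intermediate 8 of the chosen route but is reached without an enol ester, so the end game is a plain debenzylation. On bonds formed per step and on the safety of the last step this plan is as strong as or stronger than the chosen one.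
- Against it: alkoxycarbonylations run best with the alcohol as solvent or in large excess, which is not possible with a waxy C26 alcohol. With A4 near stoichiometric the alcoholysis slows, and unreacted A4 must be separated from an ester of almost the same chain length. The electron-rich alkoxystyrene A8 is prone to acid-induced oligomerisation under the sulfonic acid promoter and to the branched 2-arylpropanoate. Pressurised A9 is required, and the plan again depends on the C26 alcohol.
- Comparison: the chosen route runs under neutral conditions with the two partners close to one to one and uses no gas other than hydrogen at ambient pressure. Its only excess reagent is a hydrocarbon alkyne, which is easily parted from an ester.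

Key step: step 3

Assumption: 1-bromotetracosane 4 and the lithium acetylide ethylenediamine complex 5 are taken to be purchasable as such, and the ruthenium complex of step 3 is used as a preformed, isolated catalyst.

## Route

Step 1
Reactants: 1 3-(4-hydroxyphenyl)propanoic acid; 2 benzyl bromide
Product: 3 3-(4-benzyloxyphenyl)propanoic acid
Conditions: BnBr (1.3 equiv), NaOH (3 equiv), EtOH/H2O 4:1, reflux; wash with MTBE; aq. HCl to pH 2
Reagents that add atoms: benzyl bromide, BrCc1ccccc1
Why: Williamson ether synthesis on the dianion: in aqueous ethanol the phenoxide is far more nucleophilic than the hydrogen-bonded carboxylate, and the excess hydroxide at reflux reverses any adventitious alkylation of the carboxylate by saponification, so acidification should deliver the free acid with the phenol capped.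

Step 2
Reactants: 4 1-bromotetracosane; 5 lithium acetylide ethylenediamine complex
Product: 6 1-hexacosyne (hexacos-1-yne)
Conditions: LiC≡CH·H2NCH2CH2NH2 (2 equiv), DMSO/THF, 15 °C to rt; aq. NH4Cl
Reagents that add atoms: lithium acetylide ethylenediamine complex, [Li]C#C.NCCN
Why: SN2 alkylation of an acetylide by an unhindered primary bromide in a dipolar aprotic medium; THF as co-solvent keeps the C24 bromide in solution, and the complexed acetylide is a good carbon nucleophile but only a moderate base, which should keep E2 loss of HBr small.

Step 3
Reactants: 3 3-(4-benzyloxyphenyl)propanoic acid; 6 1-hexacosyne
Product: 7 (Z)-hexacos-1-en-1-yl 3-(4-benzyloxyphenyl)propanoate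
Conditions: Ru(η3-CH2C(CH3)CH2)2(Ph2P(CH2)4PPh2) (2 mol %), 6 (1.1 equiv), toluene, 65 °C, N2
Reagents that add atoms: none
Why: Ruthenium-catalysed anti-Markovnikov hydro-oxycarbonylation of a terminal alkyne, a known reaction type for linear 1-alkynes with aliphatic and aromatic carboxylic acids. Acid 3 protonates the two 2-methylallyl ligands (lost as isobutene) to give a divalent ruthenium bis(carboxylate) held by the chelating diphosphine; alkyne 6 coordinates and rearranges by 1,2-hydrogen shift to the vinylidene Ru=C=CH–C24H49. The carboxylate adds to the electrophilic metal-bound carbon, and protonolysis of the resulting 1-acyloxyalkenyl ruthenium species by another molecule of 3 releases the enol ester and regenerates the carboxylate complex. Oxygen can only enter at the carbon that is bound to the metal in the vinylidene, so it ends up on chain C1, which is the regioselectivity the step needs; the competing path is direct Markovnikov addition to the π-bound alkyne, which the electron-rich chelating diphosphine disfavours. The Z geometry follows from carboxylate attack with the alkyl chain turned away from the metal fragment, but it has no consequence because the alkene is hydrogenated in step 4. No ring is closed and no stereocentre is created. In the substrates, the unhindered terminal C–H of 6 secures vinylidene formation, the benzyl ether of 3 removes the only other O–H that could add or bind to ruthenium, and the neutral, anhydrous conditions leave the ether and the new enol ester untouched.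

Step 4
Reactants: 7 (Z)-hexacos-1-en-1-yl 3-(4-benzyloxyphenyl)propanoate
Product: 9 hexacosyl 3-(4-hydroxyphenyl)propanoate, via hexacosyl 3-(4-benzyloxyphenyl)propanoate 8 (not isolated)
Conditions: H2 (1 atm), 10% Pd/C, EtOAc/THF, rt to 40 °C
Reagents that add atoms: none
Why: Heterogeneous catalytic hydrogenation followed on the same catalyst by hydrogenolysis of a benzyl aryl ether: the disubstituted enol ester alkene should be saturated first to give 8, whose O-benzyl bond is then cleaved with release of toluene. The aprotic, non-nucleophilic solvent prevents acyl transfer from the enol ester before it is saturated, and the alkyl ester and the arene are inert to palladium under these conditions.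

## Compound list

1 | 3-(4-hydroxyphenyl)propanoic acid | OC(=O)CCc1ccc(O)cc1 | starting material
2 | benzyl bromide | BrCc1ccccc1 | starting material
3 | 3-(4-benzyloxyphenyl)propanoic acid | OC(=O)CCc1ccc(OCc2ccccc2)cc1 | intermediate
4 | 1-bromotetracosane | CCCCCCCCCCCCCCCCCCCCCCCCBr | starting material
5 | lithium acetylide ethylenediamine complex | [Li]C#C.NCCN | starting material
6 | 1-hexacosyne | CCCCCCCCCCCCCCCCCCCCCCCCC#C | intermediate
7 | (Z)-hexacos-1-en-1-yl 3-(4-benzyloxyphenyl)propanoate | CCCCCCCCCCCCCCCCCCCCCCCC/C=C\OC(=O)CCc1ccc(OCc2ccccc2)cc1 | intermediate
8 | hexacosyl 3-(4-benzyloxyphenyl)propanoate | CCCCCCCCCCCCCCCCCCCCCCCCCCOC(=O)CCc1ccc(OCc2ccccc2)cc1 | intermediate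
9 | hexacosyl 3-(4-hydroxyphenyl)propanoate | CCCCCCCCCCCCCCCCCCCCCCCCCCOC(=O)CCc1ccc(O)cc1 | target

## Step count and risks

Total step count: 4. Longest linear sequence: 3 steps (steps 1, 3 and 4 from 1, or steps 2, 3 and 4 from 4); the two one-step branches meet in step 3.

**Step 3 (key step).** The most likely failure is loss of regiocontrol or of catalyst activity. If vinylidene formation is slow relative to direct carboxylate attack on the π-bound alkyne, the Markovnikov adduct forms alongside 7 and would be carried by step 4 into a secondary-alkyl ester that is very hard to separate from 9. Head-to-head dimerisation of 6 at the vinylidene stage and deactivation of the air-sensitive allyl complex by traces of oxygen are the other leaks. Fallback: setting out from 3, the ester bond is made by classical carbodiimide coupling instead of alkyne addition. Acid 3 is esterified with purchased 1-hexacosanol F1 (EDC·HCl, DMAP, CH2Cl2/THF, 35 °C), which gives the saturated ester 8 as an isolated compound. 8 rejoins the route in the second half of step 4 (H2, Pd/C) and gives 9.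

**Step 4.** Three processes could interfere. Reductive cleavage of the vinyl C–O bond on the palladium surface could compete with saturation of the alkene. Acyl transfer from not yet reduced 7 to phenol could occur if debenzylation runs ahead, since an enol ester is an activated acyl donor. The waxy intermediate 8 could also crystallise from the medium and stall the debenzylation. Fallback: setting out from 7, the reduction is staged. Homogeneous hydrogenation with RhCl(PPh3)3 (monovalent rhodium) under H2 in toluene at 40 °C has no hydrogenolysis activity, saturates only the alkene and allows 8 to be isolated. The benzyl ether of 8 is then hydrogenolysed separately over Pd(OH)2 on carbon in warm THF/EtOAc, which returns to the route at 9.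

**Step 2.** E2 elimination to the terminal alkene and incomplete conversion are the risks, the latter because the C24 bromide separates from DMSO. The alkene would co-elute with 6, although it is inert in step 3 and can be removed at the stage of 7. Fallback: setting out from 4, the bromide is alkylated in homogeneous solution with commercial lithium (trimethylsilyl)acetylide, LiC≡CSiMe3, in THF/DMPU (cat. NaI, 0 °C to rt) to give trimethyl(hexacos-1-yn-1-yl)silane F2. Desilylation with K2CO3 in MeOH/THF returns to the route at 6.

**Step 1.** Competing C-benzylation of the ambident phenoxide in the protic medium, and loss of the bromide to solvolysis so that 1 remains, are the likely problems. Fallback: setting out from 1, both acidic positions are benzylated in an aprotic medium (2, 2.3 equiv, K2CO3, DMF, 60 °C) to give benzyl 3-(4-benzyloxyphenyl)propanoate F3. The benzyl ester is then saponified (LiOH, THF/MeOH/H2O, rt, then aq. HCl), which returns to the route at 3.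

## Further compounds

F1 | step 3 | 1-hexacosanol | CCCCCCCCCCCCCCCCCCCCCCCCCCO
F0 | step 4 | none | none
F2 | step 2 | trimethyl(hexacos-1-yn-1-yl)silane | CCCCCCCCCCCCCCCCCCCCCCCCC#C[Si](C)(C)C
F3 | step 1 | benzyl 3-(4-benzyloxyphenyl)propanoate | O=C(CCc1ccc(OCc2ccccc2)cc1)OCc1ccccc1
A1 | alternative 1 | hexacosyl 5-oxopentanoate | CCCCCCCCCCCCCCCCCCCCCCCCCCOC(=O)CCCC=O
A2 | alternative 1 | methyl vinyl ketone (but-3-en-2-one) | CC(=O)C=C
A3 | alternative 1 | hexacosyl 3-(4-oxocyclohex-2-en-1-yl)propanoate (racemic) | CCCCCCCCCCCCCCCCCCCCCCCCCCOC(=O)CCC1CCC(=O)C=C1
A4 | alternative 1 | 1-hexacosanol | CCCCCCCCCCCCCCCCCCCCCCCCCCO
A5 | alternative 2 | 12-[3-(4-acetoxyphenyl)propanoyloxy]dodecanoic acid | CC(=O)Oc1ccc(CCC(=O)OCCCCCCCCCCCC(=O)O)cc1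
A6 | alternative 2 | palmitic acid (hexadecanoic acid) | CCCCCCCCCCCCCCCC(=O)O
A7 | alternative 2 | hexacosyl 3-(4-acetoxyphenyl)propanoate | CCCCCCCCCCCCCCCCCCCCCCCCCCOC(=O)CCc1ccc(OC(C)=O)cc1
A8 | alternative 3 | 1-(benzyloxy)-4-vinylbenzene | C=Cc1ccc(OCc2ccccc2)cc1
A9 | alternative 3 | carbon monoxide | [C-]#[O+]
A10 | alternative 3 | hexacosyl 3-(4-benzyloxyphenyl)propanoate | CCCCCCCCCCCCCCCCCCCCCCCCCCOC(=O)CCc1ccc(OCc2ccccc2)cc1
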